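The runs were generated by integration for substances that don't exist, noise included.

The target is what we count at this bench, and this note tells whoever takes over how much of it to expect at 50 min.

all flasks: free catalyst 1.9 mol%
- north-east: starting material 0.035 M; reagent 1.3 equiv; temperature −5 °C; run made earlier
- north-west: starting material 0.035 M; reagent 0.65 equiv; temperature 6 °C; run made earlier
- south: starting material 0.035 M; reagent 0.98 equiv; temperature −5 °C; run made earlier
- gamma: starting material 0.035 M; reagent 1.30 equiv (fed, over 30 min); temperature 0 °C; all else is in the flask from the start; the feed brings no volume worth counting; time 50 min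
- beta: starting material 0.035 M; reagent 1.30 equiv (fed, over 3.0 min); temperature 0 °C; all else is in the flask from the start; the feed brings no volume worth counting; time 50 min
- epsilon: starting material 0.035 M; reagent 1.30 equiv; everything together at the start at −20 °C, warmed to 0 °C at 30 min; time 50 min
- alpha: starting material 0.035 M (fed, over 30 min); reagent 1.30 equiv; temperature 0 °C; all else is in the flask from the start; the feed brings no volume worth counting; time 50 min
- delta: starting material 0.035 M (in portions, 2, over 30 min); reagent 1.30 equiv; temperature 0 °C; first portion at the start, last at 30 min; time 50 min
- zeta: starting material 0.035 M; reagent 1.30 equiv (fed, over 30 min); the addition at −20 °C, then warmed to 0 °C; the feed brings no volume worth counting; time 50 min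

| run | time / min | target / % |
|---|---|---|
| north-east | 2.50 | 1.2 |
| north-east | 8.00 | 4.7 |
| north-east | 15.0 | 8.9 |
| north-east | 20.0 | 11.2 |
| north-east | 30.0 | 17.6 |
| north-west | 5.00 | 5.8 |
| north-west | 15.0 | 16.8 |
| north-west | 30.0 | 30.1 |
| north-west | 40.0 | 37.1 |
| north-west | 60.0 | 46.8 |
| south | 5.00 | 2.2 |
| south | 15.0 | 8.4 |
| south | 30.0 | 15.5 |
| south | 40.0 | 20.5 |
| south | 60.0 | 29.1 |

(scatter of a reading: 0.3 percentage points)



* the best flask by amount of target, in percent of the starting material charged; "all alike" if 1.5 percentage points covers them all (gamma / beta / epsilon / alpha / delta / zeta / all alike)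
* amount of target at the end, in percent of the starting material charged, gamma
* amount of target at the end, in percent of the starting material charged, beta
* amount of target at the end, in percent of the starting material charged, epsilon
* amount of target at the end, in percent of the starting material charged, alpha
* amount of target at the end, in percent of the starting material charged, delta
* amount of target at the end, in percent of the starting material charged, zeta

Follow one molecule of starting material: at the opening pace it has a steady chance each minute of becoming target. The inverse of that chance is the time the flask would need to convert the whole charge at that pace. The north-east run reached 17.6% in 30.0 min, which gives 170 min. The south run, with 0.98 equiv of reagent, reads a longer 194 min, so the pace follows the reagent charge to a power of about 0.450. The north-west run reads 89.3 min at 6 °C, and a round power of 0.5 turns this into 63.1 min at 1.3 equiv. Placing 0 °C between the two temperatures on a logarithmic scale gives 109 min; this is our conversion clock, the minutes for the whole charge at the opening pace with 1.30 equiv of reagent.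

Counting beta from the middle of its feed, we expect 44.7%. Epsilon spends 30 min at −20 °C, where the same scale gives 660 min, so we expect 22.9%. Do not let the warming slip, because a cold minute counts for less than a warm one.

The forecast names beta as best, with gamma 39%, beta 48%, epsilon 24%, alpha 41%, delta 42% and zeta 23%, and it says: “Slow reagent feeding wastes time at low reagent”. Our figure for beta is lower than its figure.

The flasks gave gamma 35.3%, beta 42.8%, epsilon 22.2%, alpha 35.4%, delta 37.4% and zeta 21.3%, with beta best.

    starting material + free catalyst → catalyst intermediate A (k = 82.0 /M/min, Ea = 47.0 kJ/mol)
    reagent + catalyst intermediate A ⇌ catalyst intermediate B (K = 34.0 /M, k = 42.0 /M/min, Ea = 42.0 kJ/mol, ΔH = −3.00 kJ/mol)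
    catalyst intermediate B ⇌ released group + catalyst intermediate C (K = 0.0900 M, k = 3.40 /min, Ea = 77.0 kJ/mol, ΔH = −11.0 kJ/mol)
    catalyst intermediate C → catalyst intermediate D (k = 180 /min, Ea = 72.0 kJ/mol)
    catalyst intermediate D → free catalyst + target (k = 2.30 /min, Ea = 75.0 kJ/mol)
    free catalyst ⇌ dormant form (K = 0.530, k = 0.0110 /min, Ea = 92.0 kJ/mol, ΔH = 9.00 kJ/mol)
    (constants at 0 °C)

Beta's 42.8% in 50 min corresponds to an average clock of 117 min, longer than the 109 min of the opening pace. In zeta, the midpoint of the turnover of the step from starting material and free catalyst to catalyst intermediate A came at 37.8 min, later than the end of the cold addition, and the clock credits the 20.0 min at 0 °C with 18.3%, while the flask ended with 21.3% of target.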